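**Retrosynthetic overview**
- Ring B (the dihydropyranone) is opened last: C–O disconnection at the enol ether gives a 4‑(3‑hydroxydecanoyl)‑3‑hydroxy‑5,6‑dihydropyran‑2‑one.
- Ring A (the δ‑lactone) is traced back to a γ‑lactone: the acyl‑bearing ring carbon is removed as the diazo carbon of a β‑silyloxy diazoketone, leaving (R)‑5‑decyldihydrofuran‑2,3‑dione (one‑carbon ring expansion in the forward sense).
- The keto lactone comes from undecanal by catalytic asymmetric 2‑(methoxycarbonyl)allylation/lactonisation (sets the decyl carbinol, R) and ozonolysis; undecanal from oct‑1‑ene and a C3 bromo acetal.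
- The diazoketone comes from octanal by catalytic asymmetric aldol addition of an acetone equivalent (sets the heptyl carbinol, R), silylation and diazo transfer; octanal from 1‑bromoheptane and DMF.
- Order of ring formation: γ‑lactone, then ring A by ring expansion, then ring B by cyclodehydration.

Assumption: the SMILES is read as the (2R,6R) isomer; where a catalyst enantiomer is not fixed by name it is specified by the aldehyde face it must attack (Si face in steps 2 and 6).

**Step 1**
Reactants: 1 1‑bromoheptane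
Product: 3 octanal, via heptylmagnesium bromide 2 (not isolated)
Conditions: Mg, THF, reflux; DMF, 0 °C to rt; 1 M HCl
Reagents that add atoms: N,N‑dimethylformamide, CN(C)C=O (formyl C and O of 3); magnesium, [Mg] (held in 2 only)
Why: Bouveault formylation, in which the Grignard reagent adds only once to DMF because the magnesium hemiaminal alkoxide survives until the acid quench releases the aldehyde.

**Step 2**
Reactants: 3 octanal; 4 2‑methoxypropene
Product: 6 (R)‑4‑hydroxyundecan‑2‑one, via enol ether 5 (not isolated)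
Conditions: Ti(OiPr)4 (5 mol%), N‑(3‑bromo‑5‑tert‑butylsalicylidene)‑2‑amino‑2'‑hydroxy‑1,1'‑binaphthyl and 3,5‑di‑tert‑butylsalicylic acid (5 mol% each; ligand enantiomer giving Si‑face attack), 2,6‑di‑tert‑butyl‑4‑methylpyridine (0.4 equiv), neat 4, 0 °C to rt; then 2 M HCl, Et2O
Reagents that add atoms: water, O (ketone oxygen of 6)
Why: Carreira‑type catalytic asymmetric aldol (carbonyl‑ene) addition of 2‑methoxypropene, in which the chiral tetravalent‑titanium Schiff‑base complex binds the aldehyde and the chosen ligand enantiomer directs Si‑face attack to set the (R)‑carbinol, after which mild acid hydrolyses the enol ether to the methyl ketone.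

**Step 3**
Reactants: 6 (R)‑4‑hydroxyundecan‑2‑one
Product: 7 (R)‑4‑[(tert‑butyldimethylsilyl)oxy]undecan‑2‑one
Conditions: TBSCl, imidazole, DMF, rt
Reagents that add atoms: tert‑butyldimethylsilyl chloride, CC(C)(C)[Si](C)(C)Cl
Why: Standard silylation of a secondary alcohol, which blocks O–H insertion and retro‑aldol pathways in the following steps and leaves the stereocentre untouched.

**Step 4**
Reactants: 7 (R)‑4‑[(tert‑butyldimethylsilyl)oxy]undecan‑2‑one
Product: 9 (R)‑4‑[(tert‑butyldimethylsilyl)oxy]‑1‑diazoundecan‑2‑one, via trifluoroacetyl diketone 8 (not isolated)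
Conditions: LiN(SiMe3)2, THF, −78 °C; CF3CO2CH2CF3; then MsN3, Et3N, H2O (1 equiv), MeCN, rt
Reagents that add atoms: methanesulfonyl azide, CS(=O)(=O)N=[N+]=[N-] (N2 of 9); 2,2,2‑trifluoroethyl trifluoroacetate, FC(F)(F)COC(=O)C(F)(F)F (CF3CO of 8 only)
Why: Danheiser detrifluoroacetylative diazo transfer, in which the kinetic enolate forms at the methyl group, trifluoroacetylation activates that carbon for N2 transfer from MsN3, and retro‑Claisen loss of the trifluoroacetyl group leaves the terminal diazoketone without touching the β‑silyloxy stereocentre.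

**Step 5**
Reactants: 10 oct‑1‑ene; 11 2‑(2‑bromoethyl)‑1,3‑dioxolane
Product: 14 undecanal, via octylborane 12 (not isolated), via acetal 13 (not isolated)
Conditions: 9‑BBN, THF, 0 °C to rt; 11, Pd(OAc)2 (4 mol%), PCy3 (8 mol%), K3PO4·H2O, THF, rt; then 2 M HCl, THF, rt
Reagents that add atoms: 9‑borabicyclo[3.3.1]nonane, B1C2CCCC1CCC2 (boron unit of 12 only); water, O (aldehyde oxygen of 14)
Why: Anti‑Markovnikov hydroboration followed by alkyl–alkyl Suzuki–Miyaura coupling (the Pd/PCy3 catalyst outruns β‑hydride elimination) joins the C8 and C3 pieces, and the acetal is hydrolysed to the aldehyde in the acidic work‑up.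

**Step 6**
Reactants: 14 undecanal; 15 methyl 2‑(bromomethyl)acrylate
Product: 18 (R)‑5‑decyl‑3‑methylenedihydrofuran‑2(3H)‑one, via trimethylsilyl ether 16 (not isolated), via hydroxy ester 17 (not isolated)
Conditions: CrCl2 (10 mol%), 1,8‑bis(4‑isopropyl‑4,5‑dihydrooxazol‑2‑yl)‑3,6‑diphenyl‑9H‑carbazole (12 mol%; enantiomer giving Si‑face attack), Mn powder, Me3SiCl, iPr2NEt (30 mol%), THF, rt; then 1 M HCl, THF, rt
Reagents that add atoms: chlorotrimethylsilane, C[Si](C)(C)Cl (silyl group of 16 only)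
Why: Catalytic asymmetric Nozaki–Hiyama–Kishi 2‑(alkoxycarbonyl)allylation, in which the allylchromium species (trivalent chromium, regenerated from CrCl2 by Mn and released by Me3SiCl) adds through a chair transition state inside the carbazole bis(oxazoline) pocket to the Si face of 14 to set the (R)‑carbinol, and acid then removes the silyl group and closes the γ‑lactone.

**Step 7**
Reactants: 18 (R)‑5‑decyl‑3‑methylenedihydrofuran‑2(3H)‑one
Product: 20 (R)‑5‑decyldihydrofuran‑2,3‑dione, via ozonide 19 (not isolated)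
Conditions: O3, CH2Cl2, −78 °C; Me2S, −78 °C to rt
Reagents that add atoms: ozone, [O-][O+]=O
Why: Criegee ozonolysis of the 1,1‑disubstituted alkene with reductive work‑up gives the α‑keto lactone (which drifts to its enol on standing and is therefore used at once) without involving the C5 stereocentre.

**Step 8**
Reactants: 20 (R)‑5‑decyldihydrofuran‑2,3‑dione; 9 (R)‑4‑[(tert‑butyldimethylsilyl)oxy]‑1‑diazoundecan‑2‑one
Product: 23 (2R,6R)‑6‑decyl‑2‑heptyl‑2,3,5,6‑tetrahydropyrano[2,3‑c]pyran‑4,8‑dione (target), via ring‑expanded silyl ether 21 (not isolated), via hydroxy ketone 22 (not isolated)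
Conditions: Sc(OTf)3 (10 mol%), 4 Å MS, CH2Cl2, −20 °C to rt; then 48% aq HF, MeCN, 0 °C to rt
Reagents that add atoms: none
Why: Proposed new method: a Lewis‑acid‑catalysed Tiffeneau–Demjanov‑type one‑carbon ring expansion of an α‑keto‑γ‑lactone by a terminal α‑diazoketone, in which Sc(OTf)3 chelates the 1,2‑dicarbonyl of the keto tautomer of 20 (the enol re‑equilibrates under the Lewis acid and N2 loss makes the addition irreversible), the diazo carbon of 9 adds to C3, and the C4 methylene, a far better migrating group than the electron‑poor lactone acyl carbon, shifts to the diazonium carbon to give the six‑membered 4‑acyl α‑keto‑δ‑lactone as its chelated enol 21, the closest known reactions being Sc(OTf)3‑catalysed ring expansions of isatins and cycloalkanones with diazo esters and Roskamp‑type homologation of aldehydes and α‑keto esters; aqueous HF then removes the silyl group and the freed hydroxyl closes ring B by hemiketalisation at C3 and dehydration, both stereocentres being retained because neither carbinol C–O bond is broken.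

**Compound list**
1 | 1‑bromoheptane | CCCCCCCBr | starting material
2 | heptylmagnesium bromide | CCCCCCC[Mg]Br | intermediate
3 | octanal | CCCCCCCC=O | intermediate
4 | 2‑methoxypropene | COC(C)=C | starting material
5 | (R)‑2‑methoxyundec‑1‑en‑4‑ol | COC(=C)C[C@H](O)CCCCCCC | intermediate
6 | (R)‑4‑hydroxyundecan‑2‑one | CC(=O)C[C@H](O)CCCCCCC | intermediate
7 | (R)‑4‑[(tert‑butyldimethylsilyl)oxy]undecan‑2‑one | CC(=O)C[C@H](O[Si](C)(C)C(C)(C)C)CCCCCCC | intermediate
8 | (R)‑6‑[(tert‑butyldimethylsilyl)oxy]‑1,1,1‑trifluorotridecane‑2,4‑dione | FC(F)(F)C(=O)CC(=O)C[C@H](O[Si](C)(C)C(C)(C)C)CCCCCCC | intermediate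
9 | (R)‑4‑[(tert‑butyldimethylsilyl)oxy]‑1‑diazoundecan‑2‑one | [N-]=[N+]=CC(=O)C[C@H](O[Si](C)(C)C(C)(C)C)CCCCCCC | intermediate
10 | oct‑1‑ene | C=CCCCCCC | starting material
11 | 2‑(2‑bromoethyl)‑1,3‑dioxolane | BrCCC1OCCO1 | starting material
12 | 9‑octyl‑9‑borabicyclo[3.3.1]nonane | CCCCCCCCB1C2CCCC1CCC2 | intermediate
13 | 2‑decyl‑1,3‑dioxolane | CCCCCCCCCCC1OCCO1 | intermediate
14 | undecanal | CCCCCCCCCCC=O | intermediate
15 | methyl 2‑(bromomethyl)acrylate | COC(=O)C(=C)CBr | starting material
16 | methyl (R)‑2‑methylidene‑4‑[(trimethylsilyl)oxy]tetradecanoate | CCCCCCCCCC[C@H](CC(=C)C(=O)OC)O[Si](C)(C)C | intermediate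
17 | methyl (R)‑4‑hydroxy‑2‑methylidenetetradecanoate | CCCCCCCCCC[C@H](CC(=C)C(=O)OC)O | intermediate
18 | (R)‑5‑decyl‑3‑methylenedihydrofuran‑2(3H)‑one | CCCCCCCCCC[C@@H]1CC(=C)C(=O)O1 | intermediate
19 | (8R)‑8‑decyl‑1,2,4,7‑tetraoxaspiro[4.4]nonan‑6‑one (spiro ozonide, both configurations at the spiro carbon) | CCCCCCCCCC[C@@H]1CC2(OOCO2)C(=O)O1 | intermediate
20 | (R)‑5‑decyldihydrofuran‑2,3‑dione (in equilibrium with its enol, (R)‑5‑decyl‑3‑hydroxyfuran‑2(5H)‑one) | CCCCCCCCCC[C@@H]1CC(=O)C(=O)O1 | intermediate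
21 | (6R)‑4‑{(3R)‑3‑[(tert‑butyldimethylsilyl)oxy]decanoyl}‑6‑decyl‑3‑hydroxy‑5,6‑dihydro‑2H‑pyran‑2‑one | CCCCCCCCCC[C@@H]1CC(C(=O)C[C@H](O[Si](C)(C)C(C)(C)C)CCCCCCC)=C(O)C(=O)O1 | intermediate
22 | (6R)‑6‑decyl‑3‑hydroxy‑4‑[(3R)‑3‑hydroxydecanoyl]‑5,6‑dihydro‑2H‑pyran‑2‑one | CCCCCCCCCC[C@@H]1CC(C(=O)C[C@H](O)CCCCCCC)=C(O)C(=O)O1 | intermediate
23 | (2R,6R)‑6‑decyl‑2‑heptyl‑2,3,5,6‑tetrahydropyrano[2,3‑c]pyran‑4,8‑dione | CCCCCCCCCC[C@@H]1CC2=C(O[C@H](CCCCCCC)CC2=O)C(=O)O1 | target

**Step count and risk**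
Total: 8 steps. Longest linear sequence: 5 steps (steps 1, 2, 3, 4, 8).

Most likely to fail, step 8 (the proposed ring expansion). The enol of 20 may be O‑alkylated by 9, the adduct may close to an epoxide, or the lactone acyl carbon may migrate instead of C4. The fallback uses known chemistry and closes ring A by an intramolecular oxalate Claisen (Dieckmann‑type) condensation; it sets out from 14 and 7 and comes back at 21, which is then treated with aqueous HF as in the second stage of step 8. Undecanal 14 is methylenated with trimethylsulfonium iodide and NaH (Corey–Chaykovsky) to racemic 2‑decyloxirane F1. This is resolved by Jacobsen hydrolytic kinetic resolution with (salen)Co(OAc) (trivalent cobalt, 0.5 mol%, 0.55 equiv water, the catalyst enantiomer that hydrolyses the S epoxide) to (R)‑2‑decyloxirane F2. Ketone 7 is condensed with 1,1‑dimethylhydrazine to the hydrazone (R)‑2‑{4‑[(tert‑butyldimethylsilyl)oxy]undecan‑2‑ylidene}‑1,1‑dimethylhydrazine F3. Deprotonation of F3 at its methyl group with LiN(iPr)2 and opening of F2 at the CH2 terminus give (11R,16R)‑16‑[(tert‑butyldimethylsilyl)oxy]‑14‑(2,2‑dimethylhydrazinylidene)tricosan‑11‑ol F4. Hydrolysis of F4 with CuCl2 in buffered aqueous THF gives (8R,13R)‑8‑[(tert‑butyldimethylsilyl)oxy]‑13‑hydroxytricosan‑10‑one F5. Acylation with methyl chlorooxoacetate and pyridine gives (11R,16R)‑16‑[(tert‑butyldimethylsilyl)oxy]‑14‑oxotricosan‑11‑yl methyl oxalate F6. LiN(SiMe3)2 (2.2 equiv, THF, −78 to 0 °C) then closes the ring; only the enolate on the CH2CH2 side can reach the oxalate carbonyl through a six‑membered transition state, so 21 is formed regioselectively.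

Second, step 6 (catalytic asymmetric allylation/lactonisation): the enantioselectivity or the chromium turnover may be poor with this long‑chain aldehyde. The fallback sets the carbinol by a different C–C bond formation and builds the keto lactone by oxidation instead of ozonolysis; it sets out from 14 and comes back at 20, so it also replaces step 7. Krische allylation of 14 ([Ir(cod)Cl]2, BINAP enantiomer giving Si‑face attack, 4‑chloro‑3‑nitrobenzoic acid, Cs2CO3, allyl acetate, iPrOH, THF, 100 °C) gives (R)‑tetradec‑1‑en‑4‑ol F7. Dihydroxylation (OsO4 cat., NMO) gives (4R)‑tetradecane‑1,2,4‑triol F8 as a mixture at C2. Oxidative lactonisation with TEMPO and (diacetoxyiodo)benzene gives (5R)‑5‑decyl‑3‑hydroxydihydrofuran‑2(3H)‑one F9. Dess–Martin oxidation gives 20.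

Third, step 2 (titanium‑catalysed aldol): the enantiomeric excess may fall short with an unbranched aldehyde. The fallback installs the oxygen by asymmetric conjugate borylation instead of an aldol; it sets out from 3 and comes back at 6. Wittig reaction of 3 with Ph3P=CHC(O)CH3 gives (E)‑undec‑3‑en‑2‑one F10. Copper‑catalysed β‑borylation (CuCl, NaOtBu, the Josiphos enantiomer that gives the R boronate, B2pin2, MeOH, THF) gives (R)‑4‑(4,4,5,5‑tetramethyl‑1,3,2‑dioxaborolan‑2‑yl)undecan‑2‑one F11. Oxidation with NaBO3·4H2O proceeds with retention to give 6.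

**Further compounds**
F1 | step 8 | racemic 2‑decyloxirane | CCCCCCCCCCC1CO1
F2 | step 8 | (R)‑2‑decyloxirane | CCCCCCCCCC[C@@H]1CO1
F3 | step 8 | (R)‑2‑{4‑[(tert‑butyldimethylsilyl)oxy]undecan‑2‑ylidene}‑1,1‑dimethylhydrazine | CC(=NN(C)C)C[C@H](O[Si](C)(C)C(C)(C)C)CCCCCCC
F4 | step 8 | (11R,16R)‑16‑[(tert‑butyldimethylsilyl)oxy]‑14‑(2,2‑dimethylhydrazinylidene)tricosan‑11‑ol | CCCCCCC[C@H](CC(=NN(C)C)CC[C@H](O)CCCCCCCCCC)O[Si](C)(C)C(C)(C)C
F5 | step 8 | (8R,13R)‑8‑[(tert‑butyldimethylsilyl)oxy]‑13‑hydroxytricosan‑10‑one | CCCCCCC[C@H](CC(=O)CC[C@H](O)CCCCCCCCCC)O[Si](C)(C)C(C)(C)C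
F6 | step 8 | (11R,16R)‑16‑[(tert‑butyldimethylsilyl)oxy]‑14‑oxotricosan‑11‑yl methyl oxalate | CCCCCCC[C@H](CC(=O)CC[C@H](OC(=O)C(=O)OC)CCCCCCCCCC)O[Si](C)(C)C(C)(C)C
F7 | step 6 | (R)‑tetradec‑1‑en‑4‑ol | C=CC[C@H](O)CCCCCCCCCC
F8 | step 6 | (4R)‑tetradecane‑1,2,4‑triol | OCC(O)C[C@H](O)CCCCCCCCCC
F9 | step 6 | (5R)‑5‑decyl‑3‑hydroxydihydrofuran‑2(3H)‑one | CCCCCCCCCC[C@@H]1CC(O)C(=O)O1
F10 | step 2 | (E)‑undec‑3‑en‑2‑one | CC(=O)/C=C/CCCCCCC
F11 | step 2 | (R)‑4‑(4,4,5,5‑tetramethyl‑1,3,2‑dioxaborolan‑2‑yl)undecan‑2‑one | CC(=O)C[C@H](B1OC(C)(C)C(C)(C)O1)CCCCCCC
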